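**Plan**
1. Enabling feature: in the 1,2-dioxolane (O1–O2–C3–C4–C5), C3 is a ketone-level carbon bonded to O2, that is a masked peroxycarbenium ion. C4–C5 with the 5-methyl group is the imprint of a 2-methyl-1-alkene whose tertiary C5 cation arises exactly where O1 must bond, so C3–C4 and O1–C5 can form in one (3+2) event.
2. Retrosynthetic cuts, in order: CO2H ⇒ CH2OH carried as its acetate (oxidation-level helper); C9′=C10′ of the phenyldiene (Horner–Wadsworth–Emmons); ring bonds C3–C4 and O1–C5 together (peroxycarbenium/alkene annulation); chain bonds C3′–C4′ (copper-catalysed coupling) and C1′–C2′ (Evans alkylation).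
3. Forward: a racemic silyl peroxyketal (2 steps) and an enantiopure 2-methyl-1-alkene with a vinyl end (4 steps) are made apart, and the only ring is closed in the annulation. The vinyl end is then cut to the aldehyde, the diene is attached, and the acetate arm is raised to the acid.
4. Stereochemistry: C2′ comes from the oxazolidinone auxiliary. C3 and C5 are set together by a chiral counter-anion acting on a planar cation, so both enantiomers of the ketal converge on one ring. 11E comes from the phosphonate and 9E from the olefination.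

Key step: step 7

Assumption: the confined imidodiphosphorimidate (IDPi) acid is available as either antipode (from (R)- or (S)-BINOL); the antipode that leads to the (3S,5R) ring of the annulation product is identified once on 2-methylhept-1-ene as a model alkene and then used.

Locants: ring O1, O2, C3 (acid arm), C4, C5 (chain); chain C1′ to C12′ counted from the ring. The two ring methyl groups of the target are cis.

**Step 1**
Reactants: 1 3-methylbut-3-en-1-yl acetate
Product: 3 3-hydroperoxy-3-methoxybutyl acetate (racemic), via carbonyl oxide 2 (not isolated)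
Conditions: O3, CH2Cl2/MeOH, −78 °C; purge with N2, concentrate cold
Reagents that add atoms: ozone O=[O+][O-]; methanol CO
Why: Criegee ozonolysis, in which the primary ozonide of the 1,1-disubstituted alkene fragments toward the more substituted carbonyl oxide 2 and formaldehyde, and methanol traps 2 as the α-methoxy hydroperoxide, whose stereocentre does not matter because it is erased in step 7.

**Step 2**
Reactants: 3 3-hydroperoxy-3-methoxybutyl acetate
Product: 4 3-methoxy-3-[(triethylsilyl)peroxy]butyl acetate (racemic)
Conditions: Et3SiCl, imidazole, DMF, 0 °C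
Reagents that add atoms: chlorotriethylsilane CC[Si](Cl)(CC)CC
Why: O-silylation of the hydroperoxide with a silyl chloride and imidazole is the standard entry to silyl peroxyketals and leaves the acetate and the ketal untouched.

**Step 3**
Reactants: 5 (4R)-4-benzyl-3-propanoyl-1,3-oxazolidin-2-one; 6 3-bromo-2-methylprop-1-ene
Product: 8 (4R)-4-benzyl-3-[(2S)-2,4-dimethylpent-4-enoyl]-1,3-oxazolidin-2-one, via sodium Z-enolate 7 (not isolated)
Conditions: NaN(SiMe3)2, THF, −78 °C; then 6, −78 → −40 °C
Reagents that add atoms: none
Why: Evans asymmetric alkylation, in which the chelated sodium Z-enolate 7 is attacked by the reactive allylic bromide on the face opposite the benzyl group, which should set the (2S) centre (later C2′ of the target) under auxiliary control.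

**Step 4**
Reactants: 8 (4R)-4-benzyl-3-[(2S)-2,4-dimethylpent-4-enoyl]-1,3-oxazolidin-2-one
Product: 9 (2S)-2,4-dimethylpent-4-en-1-ol
Conditions: LiBH4, MeOH (1 equiv), Et2O, 0 °C
Reagents that add atoms: none
Why: Reductive removal of the auxiliary by hydride attack at the exocyclic imide carbonyl should give the primary alcohol without touching the α-stereocentre or the alkene, and the oxazolidinone is recovered.

**Step 5**
Reactants: 9 (2S)-2,4-dimethylpent-4-en-1-ol
Product: 10 (2S)-2,4-dimethylpent-4-en-1-yl 4-methylbenzenesulfonate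
Conditions: TsCl, Et3N, DMAP (cat.), CH2Cl2, 0 °C → rt
Reagents that add atoms: 4-methylbenzenesulfonyl chloride Cc1ccc(cc1)S(Cl)(=O)=O
Why: Tosylation of a primary alcohol provides the leaving group for the coupling and involves no stereocentre.

**Step 6**
Reactants: 10 (2S)-2,4-dimethylpent-4-en-1-yl 4-methylbenzenesulfonate; 11 7-bromohept-1-ene
Product: 13 (4R)-2,4-dimethyldodeca-1,11-diene, via Grignard reagent 12 (not isolated)
Conditions: 11, Mg, THF, rt; then 10, Li2CuCl4 (cat.), THF, −78 °C → rt
Reagents that add atoms: none
Why: Copper-catalysed sp3–sp3 cross-coupling of a Grignard reagent with a primary tosylate (Kochi–Schlosser type) is well established for β-methyl-branched chains and leaves the stereocentre, one carbon away from the reacting CH2, untouched.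

**Step 7**
Reactants: 4 3-methoxy-3-[(triethylsilyl)peroxy]butyl acetate (racemic); 13 (4R)-2,4-dimethyldodeca-1,11-diene
Product: 16 2-[(3S,5R)-3,5-dimethyl-5-[(2R)-2-methyldec-9-en-1-yl]-1,2-dioxolan-3-yl]ethyl acetate, via peroxycarbenium ion 14 (not isolated), via tertiary carbocation 15 (not isolated)
Conditions: IDPi acid (N-triflyl imidodiphosphorimidate built from two 3,3′-diaryl-BINOL units, 5 mol %), 4 (1.5 equiv, slow addition), CH2Cl2/toluene, −78 °C
Reagents that add atoms: none
Why: Proposed new method: the silylated catalyst Et3Si–IDPi (formed in the first turnover) removes methoxide from either enantiomer of racemic 4 to give the planar peroxycarbenium ion 14 paired with the confined chiral anion; the CH2 terminus of the 2-methyl-1-alkene of 13 adds to the carbenium carbon (C3–C4 bond) to give the tertiary cation 15, and the silylated peroxide oxygen then captures that cation (O1–C5 bond) while Et3Si+ passes back to the anion, so the stereocentre of 4 is erased before the new ones are set (an enantioconvergent, stereoablative event). The closest known reaction types are the SnCl4- or TiCl4-promoted (3+2) annulation of triethylsilyl peroxyketals with 1,1-disubstituted alkenes, which makes the same two bonds without absolute control, and imidodiphosphorimidate ion-pair catalysis of additions to oxocarbenium ions from acetals and of enantioselective oxygen capture of tertiary cations from 1,1-disubstituted alkenes. The 1,2-dioxolane closes by collapse of the peroxide oxygen onto the sp2 cationic carbon, a five-membered ring closure that is the second bond of a stepwise (3+2) annulation and meets no Baldwin restriction. C3 should be controlled by the face of 14 that the anion leaves open (methyl against the longer 2-acetoxyethyl arm, with the E and Z forms of 14 equilibrating through reversible return of Et3SiOMe), and C5 by the conformation in which the same anion holds 15 during closure, giving the cis-3,5-dimethyl (3S,5R) ring, while the distant C2′ centre of 13 is expected to have little say. The step needs chemoselectivity for the 1,1-disubstituted alkene over the vinyl end (tertiary against secondary cation), ring closure instead of proton loss from 15 (the anion is a very weak base) and an inert side arm, which is why the acid is carried as a 2-acetoxyethyl group: an ester at this position would put acidic α-hydrogens and a nucleophilic carbonyl next to 14 and 15, and an ether oxygen would compete for the cation.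

**Step 8**
Reactants: 16 2-[(3S,5R)-3,5-dimethyl-5-[(2R)-2-methyldec-9-en-1-yl]-1,2-dioxolan-3-yl]ethyl acetate
Product: 18 2-[(3S,5R)-3,5-dimethyl-5-[(2R)-2-methyl-9-oxononyl]-1,2-dioxolan-3-yl]ethyl acetate, via secondary ozonide 17 (not isolated)
Conditions: O3, CH2Cl2, −78 °C; then PPh3, −78 → 0 °C
Reagents that add atoms: ozone O=[O+][O-]
Why: Criegee ozonolysis of the only remaining C=C, with the secondary ozonide 17 reduced by PPh3 far faster than the hindered di-tertiary dialkyl peroxide, should give the aldehyde with all three stereocentres untouched.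

**Step 9**
Reactants: 18 2-[(3S,5R)-3,5-dimethyl-5-[(2R)-2-methyl-9-oxononyl]-1,2-dioxolan-3-yl]ethyl acetate; 19 diethyl [(2E)-3-phenylprop-2-en-1-yl]phosphonate
Product: 21 2-[(3S,5R)-3,5-dimethyl-5-[(2R,9E,11E)-2-methyl-12-phenyldodeca-9,11-dien-1-yl]-1,2-dioxolan-3-yl]ethyl acetate, via lithiated phosphonate 20 (not isolated)
Conditions: 19, LiN(SiMe3)2, THF, −78 °C; then 18, −78 → 0 °C
Reagents that add atoms: none
Why: Horner–Wadsworth–Emmons olefination with an allylic phosphonate, in which anion 20 adds to the aldehyde much faster than to the acetate, the new C9′=C10′ bond should form E under thermodynamic control of the reversible addition, the C11′=C12′ bond keeps the E geometry of 19, and the ring carries no acidic hydrogen at this oxidation level so the base cannot open it.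

**Step 10**
Reactants: 21 2-[(3S,5R)-3,5-dimethyl-5-[(2R,9E,11E)-2-methyl-12-phenyldodeca-9,11-dien-1-yl]-1,2-dioxolan-3-yl]ethyl acetate
Product: 22 2-[(3S,5R)-3,5-dimethyl-5-[(2R,9E,11E)-2-methyl-12-phenyldodeca-9,11-dien-1-yl]-1,2-dioxolan-3-yl]ethan-1-ol
Conditions: K2CO3 (cat.), MeOH, 0 °C → rt
Reagents that add atoms: none
Why: Base-catalysed transesterification (methanolysis) of the acetate should be clean because the di-tertiary peroxide has no α-hydrogen for Kornblum–DeLaMare cleavage and tolerates carbonate in methanol.

**Step 11**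
Reactants: 22 2-[(3S,5R)-3,5-dimethyl-5-[(2R,9E,11E)-2-methyl-12-phenyldodeca-9,11-dien-1-yl]-1,2-dioxolan-3-yl]ethan-1-ol
Product: 24 2-[(3R,5R)-3,5-dimethyl-5-[(2R,9E,11E)-2-methyl-12-phenyldodeca-9,11-dien-1-yl]-1,2-dioxolan-3-yl]acetic acid, via aldehyde 23 (not isolated)
Conditions: TEMPO (cat.), PhI(OAc)2, MeCN/H2O, rt
Reagents that add atoms: water O
Why: Oxoammonium (TEMPO/PhI(OAc)2) oxidation of the primary alcohol to aldehyde 23 and, through its hydrate, to the acid is selective for CH2OH over the conjugated diene and the peroxide, and C3 is quaternary so no stereocentre can be lost (the descriptor at C3 changes from S to R only because the arm gains priority).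

**Compound list**
1 | 3-methylbut-3-en-1-yl acetate | CC(=C)CCOC(C)=O | starting material
2 | 4-acetoxybutan-2-one O-oxide (carbonyl oxide) | CC(=[O+][O-])CCOC(C)=O | intermediate
3 | 3-hydroperoxy-3-methoxybutyl acetate (racemic) | CC(OC)(OO)CCOC(C)=O | intermediate
4 | 3-methoxy-3-[(triethylsilyl)peroxy]butyl acetate (racemic) | CC(OC)(OO[Si](CC)(CC)CC)CCOC(C)=O | intermediate
5 | (4R)-4-benzyl-3-propanoyl-1,3-oxazolidin-2-one | CCC(=O)N1[C@H](Cc2ccccc2)COC1=O | starting material
6 | 3-bromo-2-methylprop-1-ene | CC(=C)CBr | starting material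
7 | sodium (Z)-enolate of 5 | [Na+].C/C=C(\[O-])N1[C@H](Cc2ccccc2)COC1=O | intermediate
8 | (4R)-4-benzyl-3-[(2S)-2,4-dimethylpent-4-enoyl]-1,3-oxazolidin-2-one | C=C(C)C[C@H](C)C(=O)N1[C@H](Cc2ccccc2)COC1=O | intermediate
9 | (2S)-2,4-dimethylpent-4-en-1-ol | C=C(C)C[C@H](C)CO | intermediate
10 | (2S)-2,4-dimethylpent-4-en-1-yl 4-methylbenzenesulfonate | C=C(C)C[C@H](C)COS(=O)(=O)c1ccc(C)cc1 | intermediate
11 | 7-bromohept-1-ene | C=CCCCCCBr | starting material
12 | hept-6-en-1-ylmagnesium bromide | C=CCCCCC[Mg]Br | intermediate
13 | (4R)-2,4-dimethyldodeca-1,11-diene | C=C(C)C[C@H](C)CCCCCCC=C | intermediate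
14 | (4-acetoxybutan-2-ylidene)(triethylsilyloxy)oxonium, the peroxycarbenium ion, paired with the catalyst anion | CC(CCOC(C)=O)=[O+]O[Si](CC)(CC)CC | intermediate
15 | tertiary carbocation at the future C5, with the new C3–C4 bond and the Et3SiOO group on (R)-configured C3 | C[C@H](CCCCCCC=C)C[C+](C)C[C@](C)(CCOC(C)=O)OO[Si](CC)(CC)CC | intermediate
16 | 2-[(3S,5R)-3,5-dimethyl-5-[(2R)-2-methyldec-9-en-1-yl]-1,2-dioxolan-3-yl]ethyl acetate | C[C@H](CCCCCCC=C)C[C@]1(C)C[C@](C)(CCOC(C)=O)OO1 | intermediate
17 | secondary ozonide (1,2,4-trioxolane) of the vinyl group of 16 | C[C@H](CCCCCCC2OCOO2)C[C@]1(C)C[C@](C)(CCOC(C)=O)OO1 | intermediate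
18 | 2-[(3S,5R)-3,5-dimethyl-5-[(2R)-2-methyl-9-oxononyl]-1,2-dioxolan-3-yl]ethyl acetate | C[C@H](CCCCCCC=O)C[C@]1(C)C[C@](C)(CCOC(C)=O)OO1 | intermediate
19 | diethyl [(2E)-3-phenylprop-2-en-1-yl]phosphonate | CCOP(=O)(C/C=C/c1ccccc1)OCC | starting material
20 | lithium salt of 19 (α-lithiated phosphonate) | [Li+].CCOP(=O)([CH-]/C=C/c1ccccc1)OCC | intermediate
21 | 2-[(3S,5R)-3,5-dimethyl-5-[(2R,9E,11E)-2-methyl-12-phenyldodeca-9,11-dien-1-yl]-1,2-dioxolan-3-yl]ethyl acetate | C[C@H](CCCCCC/C=C/C=C/c1ccccc1)C[C@]1(C)C[C@](C)(CCOC(C)=O)OO1 | intermediate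
22 | 2-[(3S,5R)-3,5-dimethyl-5-[(2R,9E,11E)-2-methyl-12-phenyldodeca-9,11-dien-1-yl]-1,2-dioxolan-3-yl]ethan-1-ol | C[C@H](CCCCCC/C=C/C=C/c1ccccc1)C[C@]1(C)C[C@](C)(CCO)OO1 | intermediate
23 | 2-[(3R,5R)-3,5-dimethyl-5-[(2R,9E,11E)-2-methyl-12-phenyldodeca-9,11-dien-1-yl]-1,2-dioxolan-3-yl]acetaldehyde | C[C@H](CCCCCC/C=C/C=C/c1ccccc1)C[C@]1(C)C[C@](C)(CC=O)OO1 | intermediate
24 | 2-[(3R,5R)-3,5-dimethyl-5-[(2R,9E,11E)-2-methyl-12-phenyldodeca-9,11-dien-1-yl]-1,2-dioxolan-3-yl]acetic acid | C[C@H](CCCCCC/C=C/C=C/c1ccccc1)C[C@]1(C)C[C@](C)(CC(=O)O)OO1 | target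

**Totals**
Total step count: 11. Longest linear sequence: 9 steps (steps 3 to 11, from 5 and 6).

**Steps most likely to fail**

Step 7 (bears the label). The chiral anion may discriminate too weakly between the two faces of the peroxycarbenium carbon or between the two modes of ring closure, or the catalyst may stall through silyl transfer to the acetate or through proton loss from the cation. The fallback uses the established achiral promoter and sorts the isomers through a covalent resolving group. It sets out from 4 and 13. SnCl4 (1 equiv) in CH2Cl2 at −78 °C should give the acetate mixture F1, which holds the four C3/C5 stereoisomers. K2CO3 in MeOH frees the alcohol mixture F2. Esterification with (2S)-2-methoxy-2-phenylacetic acid (EDC·HCl, DMAP, CH2Cl2, 0 °C) places a stereocentre and a chromophore two atoms from C3, and the (3S,5R) O-methylmandelate F3 is separated from its three diastereomers by chromatography. K2CO3 in MeOH then gives the single alcohol F4, and Ac2O in pyridine brings the fallback back to the route at 16.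

Step 9. The new C9′=C10′ bond may form with incomplete E selectivity, or the basic phosphonate anion may attack the acetate. The fallback gives up kinetic control of the geometry and uses a thermodynamic funnel. It sets out from 18. A Wittig reaction with the ylide from cinnamyltriphenylphosphonium bromide and NaN(SiMe3)2 (THF, −78 °C → rt) should give the diene acetate F5 as a 9E/9Z mixture. A catalytic amount of I2 in hexane under daylight equilibrates the aryl-conjugated diene to the E,E isomer, which is 21, where the route resumes.

Step 11. The β-peroxy aldehyde formed on the way may lose the peroxide by β-elimination, or the oxidant may attack the conjugated diene. The fallback moves the oxidation ahead of the diene and makes the olefination the last step. It sets out from 16. K2CO3 in MeOH gives the alcohol F6. CrO3/H2SO4 in acetone at 0 °C (acidic medium, no diene present) gives the acid F7. O3 in CH2Cl2 at −78 °C followed by PPh3 gives the aldehyde acid F8. Horner–Wadsworth–Emmons reaction with an excess of lithiated 19 (the first equivalent forms the lithium carboxylate, which resists α-deprotonation) followed by acidic work-up returns to the route at 24.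

**Further compounds**
F1 | step 7 | 2-[3,5-dimethyl-5-[(2R)-2-methyldec-9-en-1-yl]-1,2-dioxolan-3-yl]ethyl acetate (mixture of the four C3/C5 stereoisomers) | C[C@H](CCCCCCC=C)CC1(C)CC(C)(CCOC(C)=O)OO1
F2 | step 7 | 2-[3,5-dimethyl-5-[(2R)-2-methyldec-9-en-1-yl]-1,2-dioxolan-3-yl]ethan-1-ol (mixture of the four C3/C5 stereoisomers) | C[C@H](CCCCCCC=C)CC1(C)CC(C)(CCO)OO1
F3 | step 7 | 2-[(3S,5R)-3,5-dimethyl-5-[(2R)-2-methyldec-9-en-1-yl]-1,2-dioxolan-3-yl]ethyl (2S)-2-methoxy-2-phenylacetate | C[C@H](CCCCCCC=C)C[C@]1(C)C[C@](C)(CCOC(=O)[C@@H](OC)c2ccccc2)OO1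
F4 | step 7 | 2-[(3S,5R)-3,5-dimethyl-5-[(2R)-2-methyldec-9-en-1-yl]-1,2-dioxolan-3-yl]ethan-1-ol | C[C@H](CCCCCCC=C)C[C@]1(C)C[C@](C)(CCO)OO1
F5 | step 9 | 2-[(3S,5R)-3,5-dimethyl-5-[(2R,11E)-2-methyl-12-phenyldodeca-9,11-dien-1-yl]-1,2-dioxolan-3-yl]ethyl acetate (9E/9Z mixture) | C[C@H](CCCCCCC=C/C=C/c1ccccc1)C[C@]1(C)C[C@](C)(CCOC(C)=O)OO1
F6 | step 11 | 2-[(3S,5R)-3,5-dimethyl-5-[(2R)-2-methyldec-9-en-1-yl]-1,2-dioxolan-3-yl]ethan-1-ol | C[C@H](CCCCCCC=C)C[C@]1(C)C[C@](C)(CCO)OO1
F7 | step 11 | 2-[(3R,5R)-3,5-dimethyl-5-[(2R)-2-methyldec-9-en-1-yl]-1,2-dioxolan-3-yl]acetic acid | C[C@H](CCCCCCC=C)C[C@]1(C)C[C@](C)(CC(=O)O)OO1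
F8 | step 11 | 2-[(3R,5R)-3,5-dimethyl-5-[(2R)-2-methyl-9-oxononyl]-1,2-dioxolan-3-yl]acetic acid | C[C@H](CCCCCCC=O)C[C@]1(C)C[C@](C)(CC(=O)O)OO1
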